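Charged at 0.660 M, c(Q) came to 30.0% of the X and D together, and I took that as the points the pair could lose, one Q to each X or D, with Q the limiting reagent.

| flask | X | D | Q | Z | remark | time |
|---|---|---|---|---|---|---|
| Wednesday's | 1.1 M | 1.1 M | 0.66 M | 2.2 mM | the very flask that is asked about, followed so far |  |
| Tuesday's | 1.1 M | 1.1 M | 0.66 M | 1.1 mM | run made earlier |  |
| flask | 1.1 M | 1.1 M | 0.660 M | 2.2 mM |  | 6.0 h |

Wednesday's run (percent of the X and D together charged)

| time / min | J / % | D / % | X / % |
|---|---|---|---|
| 6.00 | 3 | 46 | 50 |
| 15.0 | 6 | 48 | 46 |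
| 30.0 | 10 | 49 | 41 |
| 50.0 | 11 | 43 | 36 |
| 60.0 | 12 | 43 | 38 |
| 80.0 | 17 | 43 | 35 |
| 120 | 18 | 43 | 32 |

Tuesday's run (percent of the X and D together charged)

| time / h | J / % | D / % | X / % |
|---|---|---|---|
| 0.333 | 4 | 50 | 46 |
| 1.00 | 9 | 48 | 41 |
| 1.50 | 11 | 46 | 37 |
| 2.50 | 15 | 45 | 32 |
| 4.00 | 18 | 42 | 31 |
| 5.00 | 18 | 41 | 32 |
| 6.00 | 18 | 41 | 30 |

(standard deviation of a reading: 1.5 percentage points)

- Z is single-handed; X and D are mirror images of each other, charged as a racemate, each of them at the stated concentration
- the numbers in the tables scatter with a standard deviation of 1.5 percentage points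

1. amount of J in the flask at 6.0 h, in percent of the X and D together charged
2. amount of D in the flask at 6.0 h, in percent of the X and D together charged
3. amount of X in the flask at 6.0 h, in percent of the X and D together charged

Down Tuesday's table, the last 3 rows held flat within the scatter, at X 31.0%, D 41.3% and J 18.0%. Wednesday's flask, with twice the Z, read at 120 min what Tuesday's read at 4.00 h, within the scatter, so I placed its 6.0 h on the flat part and took J from that plateau. Column against column, those means gave 2.51 for the selectivity factor s, the logarithm of the fraction of X left over that of D left.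

I then went round twice. Splitting the budget s to one left X 28.5% and D 41.5%. But X thinned faster, so I put those values back: s weighted by mean X over mean D became 2.16, and the second split left X 29.5% and D 40.5%.

The forecast gave J 18.3%, D 41.5% and X 30.5%, saying “It is exhaustion of Q”. My X and D each stood about 1 point lower.

The flask gave J 17.6%, D 40.5% and X 29.6%, inside the forecast's ranges. At 6.00 h Q stood at 0.33% of its charge, less than X's 59%. Applied to that X, s gives D 40.6%.

    Q + Z + X → Z + J (k = 400 M⁻² h⁻¹)
    Q + Z + D → Z + L (k = 160 M⁻² h⁻¹)
    J ⇌ L (k = 0.0700 h⁻¹)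

The neighbour flask with 1.1 M of Q has a budget of 50.0%; the same two rounds weight s to 1.88 and leave X 17.4% and D 32.6%. Computed, it holds X 17.7% and D 33.0%.

(The readings stem from a simulated flask with made-up constants.)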